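**Retrosynthetic overview**
1. The lactone ring (ring B) is closed last by forming the C4–C4a bond: an anodic, PPh3-mediated dehydrative C-alkylation of an ester-tethered (S)-benzylic alcohol, with inversion to give (4R).
2. The tether (the future O1–C2 lactone bond) comes from esterifying the non-chelated para-hydroxyl of 3-prenyl-2,4,6-trihydroxybenzophenone with (S)-3-hydroxy-3-phenylpropanoic acid; this fixes the lactone regiochemistry.
3. The prenyl C–C bond comes from C-alkylation of commercial 2,4,6-trihydroxybenzophenone, so ring A is bought with the benzoyl group in place.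
4. Ring order: aromatic ring A purchased, lactone ring B formed in the final step.

Assumption: C4 of the target is (R) (CIP order C4a > phenyl > CH2 > H), and enantiopure (S)-3-hydroxy-3-phenylpropanoic acid is taken as a purchasable building block.

**Route**

Step 1
Reactants: 1 2,4,6-trihydroxybenzophenone; 2 prenyl bromide (1-bromo-3-methylbut-2-ene)
Product: 3 phenyl[2,4,6-trihydroxy-3-(3-methylbut-2-en-1-yl)phenyl]methanone
Conditions: 2 (1.0 equiv), KOH (10% aq.), 0 °C, 2 h; recover unreacted 1
Reagents that add atoms: none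
Why: Phenolate C-alkylation of an acylphloroglucinol in water, where solvation of the oxygens favours C-attack; the two free ring positions are equivalent, so only one mono-C-prenyl isomer can form, and no stereocenter is involved.

Step 2
Reactants: 3 phenyl[2,4,6-trihydroxy-3-(3-methylbut-2-en-1-yl)phenyl]methanone; 4 (S)-3-hydroxy-3-phenylpropanoic acid
Product: 5 4-benzoyl-3,5-dihydroxy-2-(3-methylbut-2-en-1-yl)phenyl (3S)-3-hydroxy-3-phenylpropanoate
Conditions: DCC (1.05 equiv), DMAP (5 mol %), CH2Cl2, 0 °C, 1 h; use 5 promptly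
Reagents that add atoms: none
Why: Steglich esterification; the para-hydroxyl is the most acidic and the only one not hydrogen-bonded to the ketone or flanked by it, so its phenoxide is acylated in preference to the ortho-hydroxyls and to the secondary benzylic alcohol, and the purchased (S)-stereocenter is not touched.

Step 3
Reactants: 5 4-benzoyl-3,5-dihydroxy-2-(3-methylbut-2-en-1-yl)phenyl (3S)-3-hydroxy-3-phenylpropanoate
Product: 7 (4R)-6-benzoyl-5,7-dihydroxy-8-(3-methylbut-2-en-1-yl)-4-phenyl-3,4-dihydro-2H-chromen-2-one, via alkoxytriphenylphosphonium tetrafluoroborate 6 (not isolated)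
Conditions: PPh3 (1.5 equiv), 2,6-lutidine (2 equiv), Bu4NBF4 (0.1 M), CH2Cl2 (5 mM in 5), undivided cell, graphite anode, Pt cathode, 2 mA cm−2, 2.2 F mol−1, 0 °C; then 25 °C, 6 h
Reagents that add atoms: none
Why: Proposed new method: anodic oxidation of PPh3 (expected to be the most easily oxidised species present) gives Ph3P•+, which is captured by the benzylic hydroxyl and oxidised again to the alkoxyphosphonium salt 6; the only nucleophile that can reach the activated carbon intramolecularly is the ortho C–H carbon of the phenolic ring (6-exo-tet, whereas O-attack would need an eight-membered ring), so backside SN2 displacement of Ph3P=O forms C4–C4a, closes ring B and converts the purchased (S)-carbinol into (4R)-C4 by inversion, with the β-ester carbonyl disfavouring SN1 ionisation and protons reduced to H2 at the cathode; the closest known reaction type is the electrochemical Mitsunobu/Appel-type dehydration, in which anodically generated alkoxytriphenylphosphonium salts are displaced by heteroatom nucleophiles with inversion, extended here to an arene carbon nucleophile (intramolecular Friedel–Crafts-type phenol C-alkylation).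

**Compound list**

1 | 2,4,6-trihydroxybenzophenone | O=C(c1ccccc1)c1c(O)cc(O)cc1O | starting material
2 | prenyl bromide (1-bromo-3-methylbut-2-ene) | CC(C)=CCBr | starting material
3 | phenyl[2,4,6-trihydroxy-3-(3-methylbut-2-en-1-yl)phenyl]methanone | CC(C)=CCc1c(O)cc(O)c(C(=O)c2ccccc2)c1O | intermediate
4 | (S)-3-hydroxy-3-phenylpropanoic acid | O[C@@H](CC(=O)O)c1ccccc1 | starting material
5 | 4-benzoyl-3,5-dihydroxy-2-(3-methylbut-2-en-1-yl)phenyl (3S)-3-hydroxy-3-phenylpropanoate | CC(C)=CCc1c(O)c(C(=O)c2ccccc2)c(O)cc1OC(=O)C[C@H](O)c1ccccc1 | intermediate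
6 | [(1S)-3-[4-benzoyl-3,5-dihydroxy-2-(3-methylbut-2-en-1-yl)phenoxy]-3-oxo-1-phenylpropoxy]triphenylphosphonium tetrafluoroborate | CC(C)=CCc1c(O)c(C(=O)c2ccccc2)c(O)cc1OC(=O)C[C@H](O[P+](c1ccccc1)(c1ccccc1)c1ccccc1)c1ccccc1.F[B-](F)(F)F | intermediate
7 | (4R)-6-benzoyl-5,7-dihydroxy-8-(3-methylbut-2-en-1-yl)-4-phenyl-3,4-dihydro-2H-chromen-2-one | CC(C)=CCc1c(O)c(C(=O)c2ccccc2)c(O)c2c1OC(=O)C[C@@H]2c1ccccc1 | target

**Step count and risks**

Total steps: 3. Longest linear sequence: 3 (1 → 3 → 5 → 7).

Most likely to fail, first: step 3, the proposed new anodic cyclisation. The risks are competitive anodic oxidation of the phenol, base-induced elimination of 6 to the aryl cinnamate, and partial ionisation of 6 that would erode the enantiomeric purity; the ee of 7 must be checked by chiral HPLC. The fallback uses known chemistry, sets out from 4 and comes back to the route at 7.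
- Acid 4 is lactonised by carboxyl activation (PhSO2Cl, pyridine, 0 °C, retention) to (4S)-4-phenyloxetan-2-one F1.
- Copper-catalysed Grignard opening of the β-lactone at its benzylic carbon (commercial 2,4,6-trimethoxyphenylmagnesium bromide, CuBr·SMe2 10 mol %, THF/Me2S, −30 to 0 °C; SN2 with inversion) gives (3R)-3-phenyl-3-(2,4,6-trimethoxyphenyl)propanoic acid F2.
- BBr3 in CH2Cl2 removes the three methyl ethers and the acid lactonises onto an ortho-hydroxyl to give (4R)-5,7-dihydroxy-4-phenylchroman-2-one F3.
- Friedel–Crafts benzoylation (benzoyl chloride, AlCl3, nitrobenzene, 60 °C) gives, after separation from the 8-benzoyl isomer, (4R)-6-benzoyl-5,7-dihydroxy-4-phenylchroman-2-one F4.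
- C-Prenylation of the one remaining ring position with 2 (aq. KOH, 0 °C) gives 7.

Second: step 2. The free β-hydroxyl can lead to oligoesters, and acylation or acyl migration to an ortho-hydroxyl would give the wrong lactone regioisomer later. The fallback is a protecting-group approach that sets out from 4 and comes back at 5.
- Bis-silylation of 4 (TBSCl, imidazole, DMF) gives tert-butyldimethylsilyl (3S)-3-[(tert-butyldimethylsilyl)oxy]-3-phenylpropanoate F5, which is not isolated.
- Selective cleavage of the silyl ester (K2CO3, aq. MeOH/THF) gives (3S)-3-[(tert-butyldimethylsilyl)oxy]-3-phenylpropanoic acid F6.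
- Coupling of F6 with 3 (DCC, DMAP, CH2Cl2) gives 4-benzoyl-3,5-dihydroxy-2-(3-methylbut-2-en-1-yl)phenyl (3S)-3-[(tert-butyldimethylsilyl)oxy]-3-phenylpropanoate F7.
- Desilylation with HF·pyridine in THF gives 5.

Third: step 1. O-Prenylation, bis-prenylation and chroman formation lower the yield of 3. The fallback replaces direct alkylation by a sigmatropic/metathesis sequence; it sets out from 1 and comes back at 3.
- Selective O-allylation of the para-hydroxyl (allyl bromide, K2CO3, acetone) gives (2,6-dihydroxy-4-(prop-2-en-1-yloxy)phenyl)(phenyl)methanone F8.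
- Thermal aromatic Claisen rearrangement (N,N-diethylaniline, 190 °C) gives phenyl[2,4,6-trihydroxy-3-(prop-2-en-1-yl)phenyl]methanone F9.
- Olefin cross-metathesis with 2-methyl-2-butene (second-generation Grubbs catalyst, (H2IMes)(PCy3)Cl2Ru=CHPh, CH2Cl2, 40 °C) converts the allyl group into prenyl and gives 3.

**Further compounds**

F1 | step 3 | (4S)-4-phenyloxetan-2-one | O=C1C[C@@H](c2ccccc2)O1
F2 | step 3 | (3R)-3-phenyl-3-(2,4,6-trimethoxyphenyl)propanoic acid | COc1cc(OC)c([C@H](CC(=O)O)c2ccccc2)c(OC)c1
F3 | step 3 | (4R)-5,7-dihydroxy-4-phenylchroman-2-one | O=C1C[C@H](c2ccccc2)c2c(O)cc(O)cc2O1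
F4 | step 3 | (4R)-6-benzoyl-5,7-dihydroxy-4-phenylchroman-2-one | O=C1C[C@H](c2ccccc2)c2c(O)c(C(=O)c3ccccc3)c(O)cc2O1
F5 | step 2 | tert-butyldimethylsilyl (3S)-3-[(tert-butyldimethylsilyl)oxy]-3-phenylpropanoate | CC(C)(C)[Si](C)(C)O[C@@H](CC(=O)O[Si](C)(C)C(C)(C)C)c1ccccc1
F6 | step 2 | (3S)-3-[(tert-butyldimethylsilyl)oxy]-3-phenylpropanoic acid | CC(C)(C)[Si](C)(C)O[C@@H](CC(=O)O)c1ccccc1
F7 | step 2 | 4-benzoyl-3,5-dihydroxy-2-(3-methylbut-2-en-1-yl)phenyl (3S)-3-[(tert-butyldimethylsilyl)oxy]-3-phenylpropanoate | CC(C)=CCc1c(O)c(C(=O)c2ccccc2)c(O)cc1OC(=O)C[C@H](O[Si](C)(C)C(C)(C)C)c1ccccc1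
F8 | step 1 | (2,6-dihydroxy-4-(prop-2-en-1-yloxy)phenyl)(phenyl)methanone | C=CCOc1cc(O)c(C(=O)c2ccccc2)c(O)c1
F9 | step 1 | phenyl[2,4,6-trihydroxy-3-(prop-2-en-1-yl)phenyl]methanone | C=CCc1c(O)cc(O)c(C(=O)c2ccccc2)c1O
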